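- Start from the leftover: the delta run, a racemic substrate coupled under a single-handed catalyst, still reads 38.1% left-handed substrate at 90.0 min, against 47.7% right-handed substrate reckoned from the charge and its product.

| setting | zeta | eta | delta | south-west | north |
|---|---|---|---|---|---|
| left-handed substrate | 0.019 M | 0.019 M | 0.019 M | 0.019 M | 0.019 M |
| right-handed substrate | 0.019 M | 0.019 M | 0.019 M | 0.019 M | 0.019 M |
| coupling partner | 0.80 equiv (in portions, 3) | 1.8 equiv (in portions, 3) | 1.2 equiv (in portions, 3) | 1.20 equiv (in portions, 3) | 1.20 equiv (in portions, 3) |
| protic impurity | 1.9 mM | 1.9 mM | 1.9 mM | 1.90 mM | 1.90 mM |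
| precatalyst | 2 mol% | 2 mol% | 4 mol% | 2 mol% | 2 mol% |
| temperature | 30 °C | 45 °C | 30 °C | 55 °C | 35 °C |
| remark | run made earlier; portions every 5.0 min | run made earlier; portions every 5.0 min | run made earlier; portions every 5.0 min | the portions of coupling partner follow each other after 5.0 min, the first at the start | the portions of coupling partner follow each other after 5.0 min, the first at the start |
| time |  |  |  | 40 min | 40 min |

| run | time / min | left-handed product / % | right-handed product / % | left-handed substrate / % |
|---|---|---|---|---|
| zeta | 15.0 | 0 | 0.9 | 50.5 |
| zeta | 40.0 | 3.1 | 1.5 | 48.0 |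
| zeta | 60.0 | 3.6 | 2.3 | 48.1 |
| zeta | 90.0 | 3.9 | 1.1 | 44.5 |
| eta | 4.00 | 0 | 0 | 50.6 |
| eta | 10.0 | 1.0 | 0.2 | 49.5 |
| eta | 25.0 | 7.7 | 2.0 | 40.9 |
| eta | 50.0 | 15.2 | 4.9 | 36.9 |
| delta | 30.0 | 4.3 | 0.6 | 46.3 |
| delta | 50.0 | 7.5 | 1.2 | 43.0 |
| delta | 80.0 | 11.2 | 2.7 | 39.4 |
| delta | 90.0 | 13.0 | 2.3 | 38.1 |

(each reading ± 1 percentage point)

- the flask that comes out highest in excess of left-handed product over right-handed product, or "all alike" when all lie within 1.5 percentage points (south-west / north / all alike)
- excess of left-handed product over right-handed product at the end, south-west
- excess of left-handed product over right-handed product at the end, north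

- catalyst is single-handed; left-handed substrate and right-handed substrate are mirror images of each other, charged as a racemate, each of them at the stated concentration
- the analysis behind the earlier runs scatters by 1 percentage point, standard deviation
- an excess is below zero if the other one leads

- Assume both substrates meet the same catalyst and coupling partner; these then cancel, and the ratio of rates is the selectivity factor s times c(left-handed substrate)/c(right-handed substrate).
- Take the midpoint of that concentration ratio between start and end, 0.899 in delta, as the leftover factor: the product ratio divided by it gives s.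
- Reckon s at the last readings: 6.28 in delta, and 3.41 in eta, the hotter run.
- Turn the question round: for "all alike", the excess would have to stay within 1.5 percentage points across temperature.
- Hold that against the readings: delta and eta differ in excess by 19 points, but the scatter on that difference is 14 points.
- Commit, as my own reckoning, to north on top, with a tie 1.25 scatters away and no firm size for the gap.
- Set beside it the forecast: north, with 43% for south-west and 63% for north. It is surer than my reckoning: “North should therefore be clearly highest.”
- Read the flasks: north leads, with 67.0% in north and 60.4% in south-west, 17 points above the forecast.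

    coupling partner + protic impurity → quenched reagent (k = 0.420 M⁻¹ s⁻¹, Ea = 55.0 kJ mol⁻¹)
    coupling partner + catalyst + left-handed substrate → catalyst + left-handed product (k = 95.0 M⁻² s⁻¹, Ea = 35.0 kJ mol⁻¹)
    coupling partner + catalyst + right-handed substrate → catalyst + right-handed product (k = 18.0 M⁻² s⁻¹, Ea = 42.0 kJ mol⁻¹)
    2 coupling partner → self-condensation product (k = 0.0300 M⁻¹ s⁻¹, Ea = 44.0 kJ mol⁻¹)
    coupling partner + precatalyst → catalyst + spent reagent (k = 0.0130 M⁻¹ s⁻¹, Ea = 61.0 kJ mol⁻¹)
    (constants at 35 °C)

- From north to south-west the right-handed step speeds up by 2.7 and the left-handed step by 2.3. So the ratio of these two rates shrinks to 0.852 of its value. Divide south-west's product ratio, 4.05, by south-west's own leftover factor, 0.908 (delta's was 0.899), to get s = 4.46. The neighbour of south-west charged with 4.80 equiv coupling partner ends at 21.0% left-handed and 41.2% right-handed substrate, a leftover factor of 0.755. That s then expects an excess of 54.2%, and the neighbour shows 53.3%.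

All runs stem from a simulated flask for substances that don't exist.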